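**Retrosynthetic overview**
- The methylene bridge is cut last: the enol carbon C6 of the ring A acyl-trione adds to the ortho-quinone methide released from the ring B Mannich base (ring B is aspidinol).
- Feature the plan rests on: ring A without its C2 butanoyl group and C6 benzyl group is 2-methyl-2-prenylcyclohexane-1,3,5-trione. It is achiral (mirror plane through the quaternary carbon and the opposite carbonyl carbon), and its two enol oxygens on the carbons flanking the quaternary carbon are enantiotopic. Each can reach the tertiary alkene carbon of the prenyl group through a six-membered ring.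
- A catalytic enantioselective bromoetherification ties one of these oxygens to the prenyl group as a temporary bromodihydropyran ring. This makes the quaternary carbon stereogenic and leaves one CH2 between two free carbonyls for butanoylation; zinc then removes the ring and returns the prenyl group.
- The trione ring is made by Claisen cyclization of an acyclic 2,2-disubstituted 3,5-dioxohexanoate. Ring B comes from 2,4,6-trihydroxytoluene by acylation, para-O-methylation and aminomethylation.
- Ring order: ring A carbocycle (step 3), temporary pyran ring (closed in step 4, opened in step 6); ring B is aromatic from the start.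

Key step: step 4

Assumption: the sense of induction of the catalyst on this new substrate cannot be predicted, so the route is written for the catalyst that gives (3S,4aR)-9. One calibration run settles the choice between the quasi-enantiomers (DHQD)2PHAL and (DHQ)2PHAL; the configuration is to be assigned by anomalous-dispersion X-ray analysis of the bromide.
Remark: polycarbonyl compounds are drawn in one tautomeric form, and CIP descriptors refer to the tautomer drawn.

**Route**

Step 1
Reactants: 1 ethyl 2-methyl-3-oxobutanoate; 2 1-bromo-3-methylbut-2-ene (prenyl bromide)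
Product: 3 ethyl 2-acetyl-2,5-dimethylhex-4-enoate (racemic)
Conditions: NaH, THF, 0 °C; then 2, rt
Reagents that add atoms: 1-bromo-3-methylbut-2-ene, CC(C)=CCBr
Why: Acetoacetic ester alkylation, in which the sodium enolate is C-alkylated by SN2 at the primary allylic bromide; the racemic quaternary carbon does not matter because it becomes the symmetry-bearing carbon of 7.

Step 2
Reactants: 3 ethyl 2-acetyl-2,5-dimethylhex-4-enoate; 4 1-acetyl-1H-benzotriazole
Product: 5 ethyl 2-methyl-2-(3-methylbut-2-en-1-yl)-3,5-dioxohexanoate (racemic)
Conditions: MgBr2·OEt2, iPr2NEt, CH2Cl2, rt; aq. HCl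
Reagents that add atoms: 1-acetyl-1H-benzotriazole, CC(=O)n1nnc2ccccc12
Why: Crossed Claisen-type C-acylation under soft enolization, in which the magnesium-chelated keto ester is deprotonated by the amine at its only enolizable position (the acetyl CH3) and acylated by the N-acylbenzotriazole; no alkoxide is present that could cleave the alpha,alpha-disubstituted acetoacetate by retro-Claisen reaction.

Step 3
Reactants: 5 ethyl 2-methyl-2-(3-methylbut-2-en-1-yl)-3,5-dioxohexanoate
Product: 7 2-methyl-2-(3-methylbut-2-en-1-yl)cyclohexane-1,3,5-trione, via dilithium dianion 6 (not isolated)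
Conditions: LiN(iPr)2 (3.2 equiv), THF, −78 °C to 0 °C; aq. HCl
Reagents that add atoms: none
Why: Intramolecular Claisen (Dieckmann-type) condensation, in which the terminal carbanion of the 1,3-diketone dianion attacks the ester in a 6-enolendo-exo-trig closure, driven by formation of the stabilized trione enolate; ring closure makes the quaternary carbon a non-stereogenic centre, so 7 is achiral.

Step 4
Reactants: 7 2-methyl-2-(3-methylbut-2-en-1-yl)cyclohexane-1,3,5-trione; 8 N-bromosuccinimide
Product: 9 (3S,4aR)-3-bromo-2,2,4a-trimethyl-3,4-dihydro-2H-chromene-5,7(4aH,6H)-dione (bromine trans to the angular methyl)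
Conditions: hydroquinidine or hydroquinine 1,4-phthalazinediyl diether, (DHQD)2PHAL or (DHQ)2PHAL (10 mol %; the quasi-enantiomer that gives the (3S,4aR) product), CHCl3/toluene, −60 °C; aq. Na2S2O3
Reagents that add atoms: N-bromosuccinimide, O=C1CCC(=O)N1Br
Why: Proposed new method: a quinuclidine nitrogen of the catalyst ion-pairs with the vinylogous acid 7 (acidity like a carboxylic acid) while the catalyst relays Br+ from 8 to one face of the trisubstituted prenyl alkene, and the bound enol oxygen opens the bromiranium ion anti at its tertiary carbon; the closest known reactions are catalytic enantioselective bromolactonization and desymmetrizing bromoetherification, of which this would be the vinylogous enol-oxygen version. The dihydropyran ring closes in the 6-endo mode, and the gem-dimethyl terminus secures this Markovnikov opening over 5-exo attack at the secondary carbon. C3 is set by the alkene face that the catalyst brominates, and C4a is set by which of the two enantiotopic enol oxygens attacks; the two choices are coupled through a chair-like transition state with bromine equatorial (anti to the forming O–C bond) and the angular methyl axial, which gives the trans relationship. The step needs O- over C-cyclization and alkene over enol-carbon bromination: oxygen attack is the favoured six-membered closure of the planar enol, and a C-bromo-1,3-dione formed at a ring CH2 is itself a Br+ donor, so that bromination is reversible and is erased by the thiosulfate quench. The cis diastereomer formed from the same alkene face carries the opposite quaternary configuration, so it is removed by chromatography and crystallization before the ring is reopened.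

Step 5
Reactants: 9 (3S,4aR)-3-bromo-2,2,4a-trimethyl-3,4-dihydro-2H-chromene-5,7(4aH,6H)-dione; 10 butanoic acid
Product: 12 (3S,4aS)-3-bromo-6-butanoyl-5-hydroxy-2,2,4a-trimethyl-3,4-dihydro-2H-chromen-7(4aH)-one, via enol butanoate 11 (not isolated)
Conditions: DCC, DMAP, CH2Cl2, 0 °C to rt
Reagents that add atoms: butanoic acid, CCCC(=O)O
Why: Steglich-type O-acylation of the cyclic 1,3-dione followed by DMAP-mediated O-to-C acyl migration, which delivers the acyl group to C6, the only carbon between two free carbonyls, because the other side of the trione is locked as the ring enol ether; neither stereocentre is touched.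

Step 6
Reactants: 12 (3S,4aS)-3-bromo-6-butanoyl-5-hydroxy-2,2,4a-trimethyl-3,4-dihydro-2H-chromen-7(4aH)-one
Product: 13 (4R)-2-butanoyl-3,5-dihydroxy-4-methyl-4-(3-methylbut-2-en-1-yl)cyclohexa-2,5-dien-1-one
Conditions: Zn dust, AcOH, THF/EtOH, rt
Reagents that add atoms: none
Why: Boord-type reductive beta-elimination, in which zinc reduces the C–Br bond and the ring C–O bond (anti to the equatorial bromine) leaves as the stabilized acyl-trione enolate, regenerating the prenyl alkene; the bromine-bearing centre is destroyed and the quaternary carbon, not involved, stays stereogenic because of the butanoyl group.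

Step 7
Reactants: 14 2-methylbenzene-1,3,5-triol (2,4,6-trihydroxytoluene); 15 butanoyl chloride
Product: 16 1-(2,4,6-trihydroxy-3-methylphenyl)butan-1-one
Conditions: AlCl3, PhNO2, 50 °C; aq. HCl
Reagents that add atoms: butanoyl chloride, CCCC(=O)Cl
Why: Friedel–Crafts acylation of the electron-rich methylphloroglucinol, whose two free ring positions are equivalent; the first acyl group deactivates the ring against a second acylation.

Step 8
Reactants: 16 1-(2,4,6-trihydroxy-3-methylphenyl)butan-1-one; 17 dimethyl sulfate
Product: 18 1-(2,6-dihydroxy-4-methoxy-3-methylphenyl)butan-1-one (aspidinol)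
Conditions: Me2SO4 (1.0 equiv), K2CO3 (1.0 equiv), acetone, rt
Reagents that add atoms: dimethyl sulfate, COS(=O)(=O)OC
Why: Williamson-type O-methylation, selective for the hydroxyl para to the acyl group because it is the most acidic and is not hydrogen-bonded to the carbonyl as the two ortho hydroxyls are.

Step 9
Reactants: 18 1-(2,6-dihydroxy-4-methoxy-3-methylphenyl)butan-1-one; 19 N,N,N',N'-tetramethylmethanediamine
Product: 20 1-{3-[(dimethylamino)methyl]-2,6-dihydroxy-4-methoxy-5-methylphenyl}butan-1-one
Conditions: CH2(NMe2)2, 1,4-dioxane, rt to 50 °C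
Reagents that add atoms: N,N,N',N'-tetramethylmethanediamine, CN(C)CN(C)C
Why: Phenolic Mannich reaction, in which the acidic phenol opens the aminal to the iminium ion that substitutes the only unsubstituted ring carbon.

Step 10
Reactants: 13 (4R)-2-butanoyl-3,5-dihydroxy-4-methyl-4-(3-methylbut-2-en-1-yl)cyclohexa-2,5-dien-1-one; 20 1-{3-[(dimethylamino)methyl]-2,6-dihydroxy-4-methoxy-5-methylphenyl}butan-1-one
Product: 22 (4R)-2-butanoyl-6-[(3-butanoyl-2,4-dihydroxy-6-methoxy-5-methylphenyl)methyl]-3,5-dihydroxy-4-methyl-4-(3-methylbut-2-en-1-yl)cyclohexa-2,5-dien-1-one, via ortho-quinone methide 21 (not isolated)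
Conditions: toluene, 70–80 °C, N2
Reagents that add atoms: Mannich base 20, CCCC(=O)c1c(O)c(CN(C)C)c(OC)c(C)c1O
Why: Thermal loss of dimethylamine from the ortho-hydroxybenzylamine gives the ortho-quinone methide, to which C6 of 13 (its only free nucleophilic carbon) adds in a Michael addition with rearomatization of ring B; the quaternary stereocentre is not involved, and the moderate temperature avoids sigmatropic migration of the prenyl group.

**Compound list**
1 | ethyl 2-methyl-3-oxobutanoate (racemic, configurationally labile) | CCOC(=O)C(C)C(C)=O | starting material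
2 | 1-bromo-3-methylbut-2-ene (prenyl bromide) | CC(C)=CCBr | starting material
3 | ethyl 2-acetyl-2,5-dimethylhex-4-enoate (racemic) | CCOC(=O)C(C)(CC=C(C)C)C(C)=O | intermediate
4 | 1-acetyl-1H-benzotriazole | CC(=O)n1nnc2ccccc12 | starting material
5 | ethyl 2-methyl-2-(3-methylbut-2-en-1-yl)-3,5-dioxohexanoate (racemic) | CCOC(=O)C(C)(CC=C(C)C)C(=O)CC(C)=O | intermediate
6 | dilithium dianion (1,3-dienediolate) of 5 | [Li+].[Li+].CCOC(=O)C(C)(CC=C(C)C)C([O-])=CC([O-])=C | intermediate
7 | 2-methyl-2-(3-methylbut-2-en-1-yl)cyclohexane-1,3,5-trione (achiral; the same compound as 4-methyl-4-prenylcyclohexane-1,3,5-trione) | CC1(CC=C(C)C)C(=O)CC(=O)CC1=O | intermediate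
8 | N-bromosuccinimide | O=C1CCC(=O)N1Br | starting material
9 | (3S,4aR)-3-bromo-2,2,4a-trimethyl-3,4-dihydro-2H-chromene-5,7(4aH,6H)-dione, bromine trans to the angular methyl | O=C1CC(=O)[C@]2(C)C[C@H](Br)C(C)(C)OC2=C1 | intermediate
10 | butanoic acid | CCCC(=O)O | starting material
11 | enol butanoate of 9 (drawn as the 5-O-butanoyl isomer; configuration as in 9) | O=C1C=C(OC(=O)CCC)[C@]2(C)C[C@H](Br)C(C)(C)OC2=C1 | intermediate
12 | (3S,4aS)-3-bromo-6-butanoyl-5-hydroxy-2,2,4a-trimethyl-3,4-dihydro-2H-chromen-7(4aH)-one (same spatial arrangement as 9; the C4a descriptor changes only because enolization at C5 alters the CIP ranking) | CCCC(=O)C1=C(O)[C@]2(C)C[C@H](Br)C(C)(C)OC2=CC1=O | intermediate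
13 | (4R)-2-butanoyl-3,5-dihydroxy-4-methyl-4-(3-methylbut-2-en-1-yl)cyclohexa-2,5-dien-1-one | CCCC(=O)C1=C(O)[C@](C)(CC=C(C)C)C(O)=CC1=O | intermediate
14 | 2-methylbenzene-1,3,5-triol (2,4,6-trihydroxytoluene) | Cc1c(O)cc(O)cc1O | starting material
15 | butanoyl chloride | CCCC(=O)Cl | starting material
16 | 1-(2,4,6-trihydroxy-3-methylphenyl)butan-1-one | CCCC(=O)c1c(O)cc(O)c(C)c1O | intermediate
17 | dimethyl sulfate | COS(=O)(=O)OC | starting material
18 | 1-(2,6-dihydroxy-4-methoxy-3-methylphenyl)butan-1-one (aspidinol) | CCCC(=O)c1c(O)cc(OC)c(C)c1O | intermediate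
19 | N,N,N',N'-tetramethylmethanediamine | CN(C)CN(C)C | starting material
20 | 1-{3-[(dimethylamino)methyl]-2,6-dihydroxy-4-methoxy-5-methylphenyl}butan-1-one | CCCC(=O)c1c(O)c(CN(C)C)c(OC)c(C)c1O | intermediate
21 | 2-butanoyl-3-hydroxy-5-methoxy-4-methyl-6-methylidenecyclohexa-2,4-dien-1-one (ortho-quinone methide) | C=C1C(=O)C(C(=O)CCC)=C(O)C(C)=C1OC | intermediate
22 | (4R)-2-butanoyl-6-[(3-butanoyl-2,4-dihydroxy-6-methoxy-5-methylphenyl)methyl]-3,5-dihydroxy-4-methyl-4-(3-methylbut-2-en-1-yl)cyclohexa-2,5-dien-1-one (CNP0219644.1) | CCCC(=O)C1=C(O)[C@](C)(CC=C(C)C)C(O)=C(Cc2c(O)c(C(=O)CCC)c(O)c(C)c2OC)C1=O | target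

Total step count: 10
Longest linear sequence: 7 steps (steps 1–6 and step 10); ring B is made in a 3-step branch (steps 7–9).

**Steps most likely to fail**

1. Step 4 (the proposed new method). It may fail through poor discrimination of the alkene faces and of the two enol oxygens, through cyclization of an enol carbon instead of oxygen onto the bromiranium ion, or through uncatalysed background bromoetherification. The fallback gives up the desymmetrization and uses known chemistry. It sets out from 16 and 2: dearomative C-prenylation of 16 at its methyl-bearing ring carbon (NaOMe, MeOH, 0 °C) should give racemic 2-butanoyl-3,5-dihydroxy-4-methyl-4-(3-methylbut-2-en-1-yl)cyclohexa-2,5-dien-1-one F1, to be separated from the isomers prenylated at the free ring carbon or at oxygen. Preparative chromatography on a polysaccharide chiral stationary phase, or crystallization of its salts with an enantiopure amine, then separates the (4S)-enantiomer F2 and returns to the route at 13.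

2. Step 3. It may fail through attack of the enol oxygen on the ester (lactonization to a pyran-2,4-dione) or through retro-Claisen cleavage next to the quaternary carbon. The fallback inverts the roles of the two partners and sets out from 2. 3-Methylpentane-2,4-dione F3 is C-prenylated with 2 (K2CO3, acetone) to 3-methyl-3-(3-methylbut-2-en-1-yl)pentane-2,4-dione F4. Its bis-enolate (excess LiN(iPr)2, THF) is then annulated with dimethyl carbonate F5 by two Claisen condensations, through methyl 4-acetyl-4,7-dimethyl-3-oxooct-6-enoate F6, and the route is rejoined at 7.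

3. Step 10. It may fail through amine-promoted scrambling of the methylene bridge (retro-Michael and re-addition leading to symmetrical dimers), through O-alkylation, or through sluggish formation of the quinone methide. The fallback moves the aminomethyl group to ring A and sets out from 13 and 19. Mannich reaction of 13 at C6 with 19 should give (4R)-2-butanoyl-6-[(dimethylamino)methyl]-3,5-dihydroxy-4-methyl-4-(3-methylbut-2-en-1-yl)cyclohexa-2,5-dien-1-one F7. Warming F7 with aspidinol 18 releases 4-butanoyl-5-hydroxy-6-methyl-2-methylidene-6-(3-methylbut-2-en-1-yl)cyclohex-4-ene-1,3-dione F8 (configuration as in 13), which is attacked by the free ring carbon of 18 in a Friedel–Crafts-type Michael addition, rejoining the route at 22.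

Further compounds
F1 | step 4 | racemic 2-butanoyl-3,5-dihydroxy-4-methyl-4-(3-methylbut-2-en-1-yl)cyclohexa-2,5-dien-1-one | CCCC(=O)C1=C(O)C(C)(CC=C(C)C)C(O)=CC1=O
F2 | step 4 | (4S)-2-butanoyl-3,5-dihydroxy-4-methyl-4-(3-methylbut-2-en-1-yl)cyclohexa-2,5-dien-1-one | CCCC(=O)C1=C(O)[C@@](C)(CC=C(C)C)C(O)=CC1=O
F3 | step 3 | 3-methylpentane-2,4-dione | CC(=O)C(C)C(C)=O
F4 | step 3 | 3-methyl-3-(3-methylbut-2-en-1-yl)pentane-2,4-dione | CC(=O)C(C)(CC=C(C)C)C(C)=O
F5 | step 3 | dimethyl carbonate | COC(=O)OC
F6 | step 3 | methyl 4-acetyl-4,7-dimethyl-3-oxooct-6-enoate | COC(=O)CC(=O)C(C)(CC=C(C)C)C(C)=O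
F7 | step 10 | (4R)-2-butanoyl-6-[(dimethylamino)methyl]-3,5-dihydroxy-4-methyl-4-(3-methylbut-2-en-1-yl)cyclohexa-2,5-dien-1-one | CCCC(=O)C1=C(O)[C@](C)(CC=C(C)C)C(O)=C(CN(C)C)C1=O
F8 | step 10 | 4-butanoyl-5-hydroxy-6-methyl-2-methylidene-6-(3-methylbut-2-en-1-yl)cyclohex-4-ene-1,3-dione, configuration as in 13 | CCCC(=O)C1=C(O)[C@](C)(CC=C(C)C)C(=O)C(=C)C1=O
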